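**Retrosynthetic overview**
1. Feature: in ring B the contiguous centres C5, C10 and C9 (labdane numbering) carry C5-H, the angular methyl C20 and the side-chain carbon C11 on one face (a cis-decalin). This is the pattern left by an endo, suprafacial [4+2] addition of an (E)-diene C6–C7–C8–C9 to a ring A C5=C10 alkene whose C20 is a formyl group.
2. Late disconnections: C12–C13 by Negishi coupling with purchased 3-bromofuran-2(5H)-one. C8=C17 comes from a C7=C8 enol silane by aminomethylation, elimination, 1,2-reduction and Pd–formate allylic hydrogenolysis. The C20 methyl comes from CHO by reduction and Barton–McCombie deoxygenation.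
3. Key disconnection: C5–C6 and C9–C10 (ring B), giving a ring A enal and a 2-silyloxy-4-alkyl-1,3-diene.
4. Ring A enal: C5=C10 by aldol condensation of a 1,7-dialdehyde, C3–C2 by Grignard addition to a pentaerythritol-derived aldehyde, C3 set by CBS reduction. Diene: Wittig olefination, then kinetic O-silylation.
5. Ring order: dioxane (purchased), ring A (step 9), ring B (step 14), butenolide attached (step 25).

Key step: step 14

Assumption: the SMILES is read literally. C5-H, C20, C11 and the C3 oxygen then lie on one face (called α below), which is a cis-fused decalin of configuration (3R,5R,9R,10S), and this is the compound made. C4 is not a stereocentre. Labdane numbering is used for all fragments.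

**Ring A enal**

Step 1
Reactants: 1 2,2-dimethyl-1,3-dioxane-5,5-dimethanol
Product: 2 [5-(benzyloxymethyl)-2,2-dimethyl-1,3-dioxan-5-yl]methanol
Conditions: NaH (1.0 equiv), BnBr (1.0 equiv), Bu4NI (cat.), THF, 0 °C to rt
Reagents that add atoms: benzyl bromide, BrCc1ccccc1
Why: Williamson etherification of a diol with two equivalent CH2OH groups using one equivalent of base should give mainly the monoether, which is separable from diol and diether; the free arm becomes C3 and the benzylated arm C5.

Step 2
Reactants: 2 [5-(benzyloxymethyl)-2,2-dimethyl-1,3-dioxan-5-yl]methanol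
Product: 3 5-(benzyloxymethyl)-2,2-dimethyl-1,3-dioxane-5-carbaldehyde
Conditions: Dess–Martin periodinane, CH2Cl2, rt
Reagents that add atoms: none
Why: Dess–Martin oxidation handles neopentyl alcohols well, and the aldehyde has no α-hydrogen, so it can neither enolise nor eliminate an alkoxide.

Step 3
Reactants: 3 5-(benzyloxymethyl)-2,2-dimethyl-1,3-dioxane-5-carbaldehyde; 4 benzyl 4-bromobutyl ether
Product: 6 racemic 5-(benzyloxy)-1-[5-(benzyloxymethyl)-2,2-dimethyl-1,3-dioxan-5-yl]pentan-1-ol, via 4-(benzyloxy)butylmagnesium bromide 5 (not isolated)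
Conditions: 4, Mg turnings, THF, rt to 40 °C; then 3, THF, 0 °C; sat. aq NH4Cl
Reagents that add atoms: none
Why: Grignard addition of a primary alkylmagnesium bromide to a non-enolisable aldehyde forms C3–C2 and brings in C2, C1, C10 and C20; the carbinol is racemic and its configuration is set in steps 4 and 5.

Step 4
Reactants: 6 racemic 5-(benzyloxy)-1-[5-(benzyloxymethyl)-2,2-dimethyl-1,3-dioxan-5-yl]pentan-1-ol
Product: 7 5-(benzyloxy)-1-[5-(benzyloxymethyl)-2,2-dimethyl-1,3-dioxan-5-yl]pentan-1-one
Conditions: Dess–Martin periodinane, CH2Cl2, rt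
Reagents that add atoms: none
Why: Dess–Martin oxidation of the hindered secondary alcohol gives a tert-alkyl n-alkyl ketone, and benzyl ethers and the acetonide are inert to the reagent.

Step 5
Reactants: 7 5-(benzyloxy)-1-[5-(benzyloxymethyl)-2,2-dimethyl-1,3-dioxan-5-yl]pentan-1-one
Product: 8 (1R)-5-(benzyloxy)-1-[5-(benzyloxymethyl)-2,2-dimethyl-1,3-dioxan-5-yl]pentan-1-ol
Conditions: (S)-1-methyl-3,3-diphenyltetrahydro-1H,3H-pyrrolo[1,2-c][1,3,2]oxazaborole [(S)-Me-CBS, 0.1 equiv], BH3·SMe2, THF, −20 °C; MeOH quench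
Reagents that add atoms: none
Why: Corey–Bakshi–Shibata reduction: the ketone binds to the oxazaborolidine–borane complex with the quaternary C4 group as the large substituent and the CH2 chain as the small one, so the (S)-catalyst should deliver hydride to the face giving the (R)-carbinol at C3, the sense known for tert-alkyl methyl and tert-alkyl n-alkyl ketones.

Step 6
Reactants: 8 (1R)-5-(benzyloxy)-1-[5-(benzyloxymethyl)-2,2-dimethyl-1,3-dioxan-5-yl]pentan-1-ol
Product: 9 (1R)-tert-butyldimethylsilyl ether of 8
Conditions: TBSOTf, 2,6-lutidine, CH2Cl2, 0 °C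
Reagents that add atoms: tert-butyldimethylsilyl triflate, CC(C)(C)[Si](C)(C)OS(=O)(=O)C(F)(F)F
Why: O-silylation with the silyl triflate overcomes the neopentyl hindrance at C3-OH, lutidine protects the acetonide from acid, and the C–O bond and its configuration are not touched.

Step 7
Reactants: 9 (1R)-tert-butyldimethylsilyl ether of 8
Product: 10 (5R)-5-(tert-butyldimethylsilyloxy)-5-[5-(hydroxymethyl)-2,2-dimethyl-1,3-dioxan-5-yl]pentan-1-ol
Conditions: H2 (1 atm), Pd/C, EtOAc, rt
Reagents that add atoms: none
Why: Catalytic hydrogenolysis removes both benzyl ethers in one operation under neutral conditions, which leave the silyl ether and the acetonide in place and give no silyl migration.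

Step 8
Reactants: 10 (5R)-5-(tert-butyldimethylsilyloxy)-5-[5-(hydroxymethyl)-2,2-dimethyl-1,3-dioxan-5-yl]pentan-1-ol
Product: 11 5-[(1R)-1-(tert-butyldimethylsilyloxy)-5-oxopentyl]-2,2-dimethyl-1,3-dioxane-5-carbaldehyde (C5 and C20 dialdehyde)
Conditions: Dess–Martin periodinane (2.5 equiv), CH2Cl2, rt
Reagents that add atoms: none
Why: Double Dess–Martin oxidation; the two hydroxyls are too far apart for lactol formation, so both should go cleanly to aldehydes.

Step 9
Reactants: 11 5-[(1R)-1-(tert-butyldimethylsilyloxy)-5-oxopentyl]-2,2-dimethyl-1,3-dioxane-5-carbaldehyde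
Product: 13 ring A enal (11R)-11-(tert-butyldimethylsilyloxy)-3,3-dimethyl-2,4-dioxaspiro[5.5]undec-7-ene-8-carbaldehyde, via ring A aldol 12 (not isolated)
Conditions: dibenzylammonium trifluoroacetate (0.3 equiv), toluene, 50 °C
Reagents that add atoms: none
Why: Amine-salt-catalysed intramolecular aldol condensation (6-enolexo closure): only the C20 aldehyde can enolise (at C10), and the C5 aldehyde on quaternary C4 can only accept, so a single cyclohexenecarbaldehyde should form after loss of water with C3 untouched.

**Diene**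

Step 10
Reactants: 14 propane-1,3-diol
Product: 15 3-[(4-methoxybenzyl)oxy]propan-1-ol
Conditions: 14 (3 equiv), NaH (1 equiv), PMBCl (1 equiv), Bu4NI (cat.), THF, 0 °C to rt
Reagents that add atoms: 4-methoxybenzyl chloride, ClCc1ccc(OC)cc1
Why: Williamson etherification with the diol in excess favours the monoether, and surplus diol is washed out with water.

Step 11
Reactants: 15 3-[(4-methoxybenzyl)oxy]propan-1-ol
Product: 16 3-[(4-methoxybenzyl)oxy]propanal
Conditions: Dess–Martin periodinane, CH2Cl2, 0 °C to rt
Reagents that add atoms: none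
Why: Dess–Martin oxidation is base-free, which avoids β-elimination of the PMB alkoxide from the β-alkoxy aldehyde.

Step 12
Reactants: 16 3-[(4-methoxybenzyl)oxy]propanal; 17 1-(triphenylphosphoranylidene)propan-2-one
Product: 18 (E)-6-[(4-methoxybenzyl)oxy]hex-3-en-2-one
Conditions: CH2Cl2, rt to 40 °C
Reagents that add atoms: none
Why: Wittig olefination with a stabilised acyl ylide is (E)-selective and forms C8=C9 under essentially neutral conditions.

Step 13
Reactants: 18 (E)-6-[(4-methoxybenzyl)oxy]hex-3-en-2-one
Product: 20 (E)-tert-butyl({6-[(4-methoxybenzyl)oxy]hexa-1,3-dien-2-yl}oxy)dimethylsilane, via lithium dienolate 19 (not isolated)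
Conditions: LiN(iPr)2, THF, −78 °C; TBSCl, DMPU, −78 to 0 °C
Reagents that add atoms: tert-butyldimethylsilyl chloride, CC(C)(C)[Si](C)(C)Cl
Why: Kinetic deprotonation at the α′ methyl group (C6) gives the cross-conjugated enolate, O-silylation traps it as the 2-silyloxydiene, and the low temperature avoids γ-deprotonation at C11 and loss of the C12 alkoxide.

**Union and endgame**

Step 14
Reactants: 13 ring A enal; 20 (E)-2-silyloxydiene
Product: 21 cis-decalin adduct: C20 formyl on C10; C7=C8 TBS enol ether (oxygen on C7); C3 OTBS; C4 spiro-acetonide; CH2CH2OPMB on C9; C3-O, C5-H, C20 and C11 all α; (3R,5S,9R,10R)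
Conditions: Me2AlCl (1.5 equiv), 20 (2 equiv), CH2Cl2, −78 to −20 °C; quench Et3N, then H2O
Reagents that add atoms: none
Why: Me2AlCl binds the formyl oxygen of 13 and lowers the enal LUMO, so a concerted but asynchronous normal-electron-demand [4+2] cycloaddition should occur in which C5–C6 forms ahead of C9–C10; the closest known reaction type is the Lewis-acid-promoted Diels–Alder reaction of cycloalk-1-enecarbaldehydes with 2-silyloxy-1,3-dienes, which gives cis-fused bicycles with an angular formyl group. Ring B (C5, C6, C7, C8, C9, C10) closes as a cyclohexene by intermolecular annulation onto the C5=C10 edge of ring A. C5 and C10 are tied to each other by suprafacial addition to a ring alkene in which C5-H and the formyl group are cis, so only a cis fusion can result, and C9 is set by the (E) geometry of C8=C9 together with the endo position of the aluminium-bound formyl group, which places C11 syn to C20. The absolute sense comes from C3: with the silyloxy group equatorial on the half-chair, the pseudoaxial CH2O arm of the spiro-dioxane lies on the same α face as the C3 oxygen and shields C5 there, so the diene should bond from the β face. Regioselectivity requires the nucleophilic terminus C6 to meet the enal β-carbon C5, which the para-directing 2-silyloxy and ortho-directing 4-alkyl groups both favour, and C6 being an unsubstituted CH2 is what lets it reach the neopentyl C5. Chemoselectivity for C=C over aldol-type attack at C20 is helped by the bulky TBS group (slow silyl transfer) and by a mild dialkylaluminium chloride at low temperature, which should also spare the acetonide and the PMB ether.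

Step 15
Reactants: 21 cis-decalin adduct
Product: 22 C20 primary alcohol (CH2OH on C10; enol silane and all other groups and stereocentres as in 21)
Conditions: i-Bu2AlH (1.5 equiv), CH2Cl2, −78 °C; aq potassium sodium tartrate
Reagents that add atoms: none
Why: Aluminium hydride reduction of the non-enolisable angular aldehyde in an aprotic medium with a near-neutral work-up keeps the C7=C8 enol silane as a regiodefined masked ketone.

Step 16
Reactants: 22 C20 primary alcohol
Product: 24 C20 O-alkyl S-methyl xanthate (CH2OC(=S)SMe on C10), via sodium xanthate 23 (not isolated)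
Conditions: NaH, THF, 0 °C; CS2; then MeI, rt
Reagents that add atoms: carbon disulfide, S=C=S; iodomethane, CI
Why: Xanthate ester formation (alkoxide addition to CS2, then S-methylation) works for hindered alcohols, and with C10 quaternary there is no β-hydrogen, so Chugaev elimination cannot occur later.

Step 17
Reactants: 24 C20 xanthate
Product: 25 C20 methyl compound (angular CH3 on C10; C7=C8 TBS enol ether; C3 OTBS; acetonide; C12 OPMB); (3R,5R,9R,10S)
Conditions: Bu3SnH, AIBN [2,2′-azobis(2-methylpropionitrile), cat.], toluene, 110 °C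
Reagents that add atoms: none
Why: Barton–McCombie deoxygenation: stannyl radical adds to C=S, the C20–O bond fragments at reflux, and the neopentyl radical is reduced by the stannane faster than it can add to the electron-rich C7=C8 bond, while any 1,5-hydrogen transfer from C12 leads to the same product; no stereocentre is involved.

Step 18
Reactants: 25 C20 methyl enol silane
Product: 26 Mannich base (C7 ketone; CH2NMe2 on C8, epimer mixture at C8)
Conditions: Me2N=CH2 I (Eschenmoser's salt, 1.5 equiv), CH2Cl2, rt; aq NaHCO3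
Reagents that add atoms: dimethyl(methylidene)ammonium iodide, C=[N+](C)C.[I-]
Why: Mannich-type aminomethylation of a silyl enol ether occurs only at the enol β-carbon C8, so C17 enters regiospecifically, and the C8 configuration does not matter because it is lost in step 19.

Step 19
Reactants: 26 Mannich base
Product: 28 α-methylene ketone (C8=C17 exocyclic; C7 ketone), via trimethylammonium iodide 27 (not isolated)
Conditions: MeI, Et2O–CH2Cl2, rt; then DBU, CH2Cl2, 0 °C to rt
Reagents that add atoms: none
Why: Quaternisation followed by E1cB (Hofmann-type) elimination of trimethylamine is the standard way from a Mannich base to an α-methylene ketone, and C9 and C5 are not acidified by the enone, so they should not epimerise.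

Step 20
Reactants: 28 α-methylene ketone
Product: 29 allylic alcohol (C7-OH, epimer mixture at C7; C8=C17)
Conditions: NaBH4, CeCl3·7H2O, MeOH, −78 to 0 °C
Reagents that add atoms: none
Why: Luche reduction gives 1,2-reduction of the enone, and the C7 configuration is irrelevant because C7 becomes CH2 in step 22.

Step 21
Reactants: 29 allylic alcohol
Product: 30 C7 methyl carbonate (epimer mixture at C7)
Conditions: ClCO2Me, pyridine, 4-(dimethylamino)pyridine (cat.), CH2Cl2, 0 °C
Reagents that add atoms: methyl chloroformate, COC(=O)Cl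
Why: Acylation of the secondary allylic alcohol installs a leaving group that ionises readily with palladium and liberates its own base.

Step 22
Reactants: 30 C7 methyl carbonate
Product: 31 exocyclic alkene (C8=C17; C7 CH2; C3 OTBS; acetonide; C12 OPMB); (3R,5R,9R,10S)
Conditions: Pd2(dba)3·CHCl3 (2.5 mol %), PBu3 (5 mol %), HCO2H, Et3N, THF, rt to 40 °C
Reagents that add atoms: none
Why: Palladium-catalysed hydrogenolysis of an allylic carbonate with formate (Tsuji-type allylic reduction): zerovalent palladium ionises both C7 epimers to the same C7–C8–C17 π-allyl complex, and with PBu3 the palladium formate sits at the unhindered terminus C17 and passes hydride to the more substituted terminus C7 as CO2 is lost, leaving the exocyclic C8=C17 alkene.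

Step 23
Reactants: 31 exocyclic alkene PMB ether
Product: 32 C12 primary alcohol
Conditions: DDQ, CH2Cl2–pH 7 phosphate buffer, 0 °C
Reagents that add atoms: none
Why: Oxidative PMB cleavage by hydride abstraction from the electron-rich benzylic position leaves the silyl ether, the acetonide and the unactivated 1,1-disubstituted alkene alone.

Step 24
Reactants: 32 C12 primary alcohol
Product: 33 C12 primary iodide
Conditions: I2, PPh3, imidazole, CH2Cl2, 0 °C to rt
Reagents that add atoms: iodine, II
Why: Appel-type iodination proceeds by SN2 displacement of the alkoxyphosphonium ion at the unhindered C12, and imidazole buffers the medium for the acetonide.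

Step 25
Reactants: 33 C12 primary iodide; 34 3-bromofuran-2(5H)-one
Product: 36 protected target (α-alkyl butenolide on C12; C3 OTBS; C18/C19 acetonide), via alkylzinc iodide 35 (not isolated)
Conditions: Zn dust, LiCl, THF, 40 °C; then 34, PdCl2(dppf) (5 mol %), THF, rt to 50 °C
Reagents that add atoms: none
Why: Negishi coupling: zinc insertion into the primary C12–I bond tolerates silyl ether, acetal and alkene (C12 stands in a 4-pentenyl relation to C8=C17 and has no easy ring closure), and the alkylzinc transmetallates to the alkenylpalladium bromide from the α-bromobutenolide, with the wide-bite-angle dppf favouring reductive elimination over β-hydride loss, as known for α-halo enones and enoates.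

Step 26
Reactants: 36 protected target
Product: 37 target, 3-{2-[(1R,4aR,6R,8aS)-6-hydroxy-5,5-bis(hydroxymethyl)-8a-methyl-2-methylidenedecahydronaphthalen-1-yl]ethyl}furan-2(5H)-one
Conditions: 48% aq HF, MeCN, 0 °C to rt
Reagents that add atoms: none
Why: Acidic fluoride deprotection hydrolyses the acetonide and cleaves the C3 silyl ether in one operation under conditions mild enough to leave the exocyclic alkene and the butenolide unchanged.

**Compound list**
1 | 2,2-dimethyl-1,3-dioxane-5,5-dimethanol | CC1(C)OCC(CO)(CO)CO1 | starting material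
2 | [5-(benzyloxymethyl)-2,2-dimethyl-1,3-dioxan-5-yl]methanol | CC1(C)OCC(CO)(COCc2ccccc2)CO1 | intermediate
3 | 5-(benzyloxymethyl)-2,2-dimethyl-1,3-dioxane-5-carbaldehyde | CC1(C)OCC(C=O)(COCc2ccccc2)CO1 | intermediate
4 | benzyl 4-bromobutyl ether | BrCCCCOCc1ccccc1 | starting material
5 | 4-(benzyloxy)butylmagnesium bromide | Br[Mg]CCCCOCc1ccccc1 | intermediate
6 | racemic 5-(benzyloxy)-1-[5-(benzyloxymethyl)-2,2-dimethyl-1,3-dioxan-5-yl]pentan-1-ol | CC1(C)OCC(COCc2ccccc2)(CO1)C(O)CCCCOCc1ccccc1 | intermediate
7 | 5-(benzyloxy)-1-[5-(benzyloxymethyl)-2,2-dimethyl-1,3-dioxan-5-yl]pentan-1-one | CC1(C)OCC(COCc2ccccc2)(CO1)C(=O)CCCCOCc1ccccc1 | intermediate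
8 | (1R)-5-(benzyloxy)-1-[5-(benzyloxymethyl)-2,2-dimethyl-1,3-dioxan-5-yl]pentan-1-ol | CC1(C)OCC(COCc2ccccc2)(CO1)[C@H](O)CCCCOCc1ccccc1 | intermediate
9 | (1R)-TBS ether of 8 | CC1(C)OCC(COCc2ccccc2)(CO1)[C@H](O[Si](C)(C)C(C)(C)C)CCCCOCc1ccccc1 | intermediate
10 | (5R)-5-(tert-butyldimethylsilyloxy)-5-[5-(hydroxymethyl)-2,2-dimethyl-1,3-dioxan-5-yl]pentan-1-ol | CC1(C)OCC(CO)(CO1)[C@H](O[Si](C)(C)C(C)(C)C)CCCCO | intermediate
11 | 5-[(1R)-1-(tert-butyldimethylsilyloxy)-5-oxopentyl]-2,2-dimethyl-1,3-dioxane-5-carbaldehyde | CC1(C)OCC(C=O)(CO1)[C@H](O[Si](C)(C)C(C)(C)C)CCCC=O | intermediate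
12 | ring A aldol (C5-OH, C10-CHO, both centres unspecified) | O=CC1C(O)C2(COC(C)(C)OC2)[C@H](O[Si](C)(C)C(C)(C)C)CC1 | intermediate
13 | ring A enal, (11R)-11-(tert-butyldimethylsilyloxy)-3,3-dimethyl-2,4-dioxaspiro[5.5]undec-7-ene-8-carbaldehyde | O=CC1=CC2(COC(C)(C)OC2)[C@H](O[Si](C)(C)C(C)(C)C)CC1 | intermediate
14 | propane-1,3-diol | OCCCO | starting material
15 | 3-[(4-methoxybenzyl)oxy]propan-1-ol | OCCCOCc1ccc(OC)cc1 | intermediate
16 | 3-[(4-methoxybenzyl)oxy]propanal | O=CCCOCc1ccc(OC)cc1 | intermediate
17 | 1-(triphenylphosphoranylidene)propan-2-one | CC(=O)C=P(c1ccccc1)(c1ccccc1)c1ccccc1 | starting material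
18 | (E)-6-[(4-methoxybenzyl)oxy]hex-3-en-2-one | CC(=O)/C=C/CCOCc1ccc(OC)cc1 | intermediate
19 | lithium dienolate of 18 | [Li]OC(=C)/C=C/CCOCc1ccc(OC)cc1 | intermediate
20 | (E)-tert-butyl({6-[(4-methoxybenzyl)oxy]hexa-1,3-dien-2-yl}oxy)dimethylsilane | C=C(O[Si](C)(C)C(C)(C)C)/C=C/CCOCc1ccc(OC)cc1 | intermediate
21 | cis-decalin Diels–Alder adduct, C20 formyl, C7=C8 enol silane | C1=C(O[Si](C)(C)C(C)(C)C)C[C@H]2C3(COC(C)(C)OC3)[C@H](O[Si](C)(C)C(C)(C)C)CC[C@@]2(C=O)[C@@H]1CCOCc1ccc(OC)cc1 | intermediate
22 | C20 primary alcohol | C1=C(O[Si](C)(C)C(C)(C)C)C[C@H]2C3(COC(C)(C)OC3)[C@H](O[Si](C)(C)C(C)(C)C)CC[C@@]2(CO)[C@@H]1CCOCc1ccc(OC)cc1 | intermediate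
23 | sodium xanthate of 22 | C1=C(O[Si](C)(C)C(C)(C)C)C[C@H]2C3(COC(C)(C)OC3)[C@H](O[Si](C)(C)C(C)(C)C)CC[C@@]2(COC(=S)[S-])[C@@H]1CCOCc1ccc(OC)cc1.[Na+] | intermediate
24 | C20 S-methyl xanthate | C1=C(O[Si](C)(C)C(C)(C)C)C[C@H]2C3(COC(C)(C)OC3)[C@H](O[Si](C)(C)C(C)(C)C)CC[C@@]2(COC(=S)SC)[C@@H]1CCOCc1ccc(OC)cc1 | intermediate
25 | C20 methyl enol silane | C1=C(O[Si](C)(C)C(C)(C)C)C[C@H]2C3(COC(C)(C)OC3)[C@H](O[Si](C)(C)C(C)(C)C)CC[C@@]2(C)[C@@H]1CCOCc1ccc(OC)cc1 | intermediate
26 | Mannich base (C8 unspecified) | CN(C)CC1C(=O)C[C@H]2C3(COC(C)(C)OC3)[C@H](O[Si](C)(C)C(C)(C)C)CC[C@@]2(C)[C@@H]1CCOCc1ccc(OC)cc1 | intermediate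
27 | trimethylammonium iodide of 26 | C[N+](C)(C)CC1C(=O)C[C@H]2C3(COC(C)(C)OC3)[C@H](O[Si](C)(C)C(C)(C)C)CC[C@@]2(C)[C@@H]1CCOCc1ccc(OC)cc1.[I-] | intermediate
28 | α-methylene ketone | C=C1C(=O)C[C@H]2C3(COC(C)(C)OC3)[C@H](O[Si](C)(C)C(C)(C)C)CC[C@@]2(C)[C@@H]1CCOCc1ccc(OC)cc1 | intermediate
29 | C7 allylic alcohol (C7 unspecified) | C=C1C(O)C[C@H]2C3(COC(C)(C)OC3)[C@H](O[Si](C)(C)C(C)(C)C)CC[C@@]2(C)[C@@H]1CCOCc1ccc(OC)cc1 | intermediate
30 | C7 methyl carbonate (C7 unspecified) | C=C1C(OC(=O)OC)C[C@H]2C3(COC(C)(C)OC3)[C@H](O[Si](C)(C)C(C)(C)C)CC[C@@]2(C)[C@@H]1CCOCc1ccc(OC)cc1 | intermediate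
31 | exocyclic alkene PMB ether | C=C1CC[C@H]2C3(COC(C)(C)OC3)[C@H](O[Si](C)(C)C(C)(C)C)CC[C@@]2(C)[C@@H]1CCOCc1ccc(OC)cc1 | intermediate
32 | C12 primary alcohol | C=C1CC[C@H]2C3(COC(C)(C)OC3)[C@H](O[Si](C)(C)C(C)(C)C)CC[C@@]2(C)[C@@H]1CCO | intermediate
33 | C12 primary iodide | C=C1CC[C@H]2C3(COC(C)(C)OC3)[C@H](O[Si](C)(C)C(C)(C)C)CC[C@@]2(C)[C@@H]1CCI | intermediate
34 | 3-bromofuran-2(5H)-one | O=C1OCC=C1Br | starting material
35 | C12 alkylzinc iodide | C=C1CC[C@H]2C3(COC(C)(C)OC3)[C@H](O[Si](C)(C)C(C)(C)C)CC[C@@]2(C)[C@@H]1CC[Zn]I | intermediate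
36 | protected target | C=C1CC[C@H]2C3(COC(C)(C)OC3)[C@H](O[Si](C)(C)C(C)(C)C)CC[C@@]2(C)[C@@H]1CCC1=CCOC1=O | intermediate
37 | CNP0146463.1 | C=C1CC[C@H]2C(CO)(CO)[C@H](O)CC[C@@]2(C)[C@@H]1CCC1=CCOC1=O | target

**Step count**
Total step count: 26. Longest linear sequence: 22 steps (steps 1–9, then 14–26). The diene arm is 4 steps (steps 10–13).

**Steps most likely to fail**

Step 14. The neopentyl environment of C5 may slow the cycloaddition so much that other processes take over. These are aldol-type attack of the enol silane at the formyl carbon, Lewis-acid desilylation of the diene, a stepwise Michael pathway with loss of the cis fusion, and poor facial selectivity if the half-chair with an axial C3 silyloxy group reacts.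

The fallback forms the same two bonds intramolecularly through a C20–O–C12 ester tether. It sets out from 13 and 18.
- Pinnick oxidation of 13 (NaClO2, NaH2PO4, 2-methylbut-2-ene, t-BuOH–H2O) gives ring A carboxylic acid F1.
- DDQ in wet CH2Cl2 frees (E)-6-hydroxyhex-3-en-2-one F2 from 18.
- Carbodiimide esterification (EDC·HCl, 4-(dimethylamino)pyridine, CH2Cl2) joins them to keto ester F3.
- Kinetic silylation (LiN(SiMe3)2, TBSCl, THF–DMPU, −78 °C) gives silyloxytriene F4.
- Heating F4 in toluene in a sealed tube with 2,6-di-tert-butyl-4-methylphenol closes ring B and a six-membered lactone together to give tetracyclic lactone F5. The tether fixes the regiochemistry, and the carbonyl-endo folding should keep C11 syn to C20.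
- LiAlH4 in Et2O at 0 °C opens the lactone to C12,C20 diol F6.
- Selective Williamson etherification of the unhindered C12 hydroxyl (NaH 1 equiv, PMBCl, Bu4NI, THF) comes back to the route at 22.

Step 17. Fragmentation of the primary neopentyl C20–O bond may be slow, so the stannyl adduct radical is reduced instead and the alcohol is returned. Prolonged heating may also erode the enol silane.

The fallback removes the oxygen at the aldehyde level by hydride reduction of a sulfonylhydrazone, so steps 15 and 16 are not needed. It sets out from 21.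
- TsNHNH2 in THF at rt gives C20 tosylhydrazone F7.
- Catecholborane in CHCl3 at −10 °C, then NaOAc·3H2O at reflux, reduces the C=N bond. The resulting diazene collapses with loss of nitrogen to the methyl group, and the sequence comes back to the route at 25.

Step 25. Zinc insertion may be sluggish or followed by protodemetalation. The alkylpalladium species may suffer β-hydride elimination, or the bromobutenolide may decompose before it couples.

The fallback forms C12–C13 by enolate alkylation and creates the ring alkene afterwards. It sets out from 33.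
- The lithium enolate of purchased 3-(phenylsulfanyl)oxolan-2-one (LiN(iPr)2, THF–DMPU, −78 °C to rt) is alkylated by the iodide to give α-phenylsulfanyl lactone F8.
- mCPBA (1.0 equiv, CH2Cl2, −78 °C) oxidises sulfur faster than the alkene to give sulfoxide F9.
- Thermal syn elimination (toluene, CaCO3, 110 °C) towards C14 comes back to the route at 36.

**Further compounds**
F1 | step 14 | ring A carboxylic acid | OC(=O)C1=CC2(COC(C)(C)OC2)[C@H](O[Si](C)(C)C(C)(C)C)CC1
F2 | step 14 | (E)-6-hydroxyhex-3-en-2-one | CC(=O)/C=C/CCO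
F3 | step 14 | keto ester | CC(=O)/C=C/CCOC(=O)C1=CC2(COC(C)(C)OC2)[C@H](O[Si](C)(C)C(C)(C)C)CC1
F4 | step 14 | silyloxytriene | C=C(O[Si](C)(C)C(C)(C)C)/C=C/CCOC(=O)C1=CC2(COC(C)(C)OC2)[C@H](O[Si](C)(C)C(C)(C)C)CC1
F5 | step 14 | tetracyclic lactone | C1=C(O[Si](C)(C)C(C)(C)C)C[C@H]2C3(COC(C)(C)OC3)[C@H](O[Si](C)(C)C(C)(C)C)CC[C@@]2(C(=O)OCC3)[C@@H]13
F6 | step 14 | C12,C20 diol | C1=C(O[Si](C)(C)C(C)(C)C)C[C@H]2C3(COC(C)(C)OC3)[C@H](O[Si](C)(C)C(C)(C)C)CC[C@@]2(CO)[C@@H]1CCO
F7 | step 17 | C20 tosylhydrazone | C1=C(O[Si](C)(C)C(C)(C)C)C[C@H]2C3(COC(C)(C)OC3)[C@H](O[Si](C)(C)C(C)(C)C)CC[C@@]2(/C=N/NS(=O)(=O)c2ccc(C)cc2)[C@@H]1CCOCc1ccc(OC)cc1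
F8 | step 25 | α-phenylsulfanyl lactone | C=C1CC[C@H]2C3(COC(C)(C)OC3)[C@H](O[Si](C)(C)C(C)(C)C)CC[C@@]2(C)[C@@H]1CCC1(Sc2ccccc2)CCOC1=O
F9 | step 25 | sulfoxide | C=C1CC[C@H]2C3(COC(C)(C)OC3)[C@H](O[Si](C)(C)C(C)(C)C)CC[C@@]2(C)[C@@H]1CCC1(S(=O)c2ccccc2)CCOC1=O
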